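**Strategy.** In eremophilane numbering, ring B (C5–C6–C7–C8–C9–C10) is disconnected at the C9–C10 bond. The feature exploited is the quaternary carbon C5 (bearing the C14 methyl): its two ring-A neighbours, C4 and C10, can both be carbonyls of an achiral 2-methylcyclohexane-1,3-dione. A proline-catalysed intramolecular aldol condensation of the derived triketone, 2-methyl-2-(3-oxobutyl)cyclohexane-1,3-dione, lets C9 attack C10. This closes ring B and, by choosing between the two enantiotopic carbonyls, fixes C5 in one operation. The other five stereocentres (C3, C4, C10, C9, C7) are then relayed from C5 by substrate control, the former C4 carbonyl becoming the C15 methyl. Both senecioates are attached last.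

Key step: step 2

Remark on the chemistry: eremophilane numbering is used throughout (ring A = C1–C2–C3–C4–C5–C10, ring B = C5–C6–C7–C8–C9–C10, C14 = methyl on C5, C15 = methyl on C4, C11–C13 = isopropenyl). β is the face of the C5 methyl. The target is (3R,4R,5R,7R,9R,10S): 3α- and 9β-acyloxy, 4β- and 5β-methyl, 7β-isopropenyl, 10β-H (cis-decalin).

Step 1
Reactants: 1 2-methylcyclohexane-1,3-dione; 2 methyl vinyl ketone
Product: 3 2-methyl-2-(3-oxobutyl)cyclohexane-1,3-dione
Conditions: AcOH (cat.), hydroquinone (cat.), H2O, 75 °C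
Reagents that add atoms: none
Why: Michael addition of the acidic dione carbon (future C5) to the enone forms the C5–C6 bond and a still achiral quaternary carbon, so no stereocentre has to be controlled.

Step 2
Reactants: 3 2-methyl-2-(3-oxobutyl)cyclohexane-1,3-dione
Product: 6 (S)-Wieland–Miescher ketone, via proline enamine 4 (not isolated), via bicyclic ketol 5 (not isolated)
Conditions: L-proline (30 mol%), DMSO, rt
Reagents that add atoms: none
Why: Hajos–Parrish–Eder–Sauer–Wiechert reaction: L-proline condenses with the side-chain ketone (C8) to enamine 4, whose carbon C9 adds to one ring carbonyl (C10) that the carboxylic acid activates by hydrogen bonding in a chair-like transition state, and ketol 5 then loses water to the Δ9(10)-enone. Ring B closes in a 6-(enolendo)-exo-trig aldol addition, the enamine C8=C9 bond lying inside the new ring and the attacked C10=O bond outside it. The only stereocentre that survives dehydration, quaternary C5, is set by the catalyst, which must distinguish the enantiotopic carbonyls C4 and C10; L-proline should favour the transition state leading to the (S)-enone. Regioselectivity is secured by the substrate, because an enamine toward C7 could only close a four-membered ring, and C5 carries no hydrogen and cannot racemise. The step needs enantiotopic-group selectivity only, and 6 can be enriched by crystallisation if required.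

Step 3
Reactants: 6 (S)-Wieland–Miescher ketone
Product: 7 (R)-4a-methyl-5-methylidene-4,4a,5,6,7,8-hexahydronaphthalen-2(3H)-one
Conditions: Ph3PCH3Br, KOtBu, THF, 0 °C → rt
Reagents that add atoms: methyltriphenylphosphonium bromide C[P+](c1ccccc1)(c1ccccc1)c1ccccc1.[Br-]
Why: Wittig methylenation should be chemoselective for the saturated C4 ketone, because the C8 carbonyl is deactivated as a conjugated (and, under the basic conditions, reversibly enolised) ketone, and it brings in C15 without creating a stereocentre.

Step 4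
Reactants: 7 (R)-4a-methyl-5-methylidene-4,4a,5,6,7,8-hexahydronaphthalen-2(3H)-one
Product: 8 (4aS,6R)-6-hydroxy-4a-methyl-5-methylidene-4,4a,5,6,7,8-hexahydronaphthalen-2(3H)-one (3α-alcohol)
Conditions: SeO2 (0.5 equiv), t-BuOOH, CH2Cl2, 0 °C → rt
Reagents that add atoms: selenium dioxide O=[Se]=O; tert-butyl hydroperoxide CC(C)(C)OO
Why: Riley allylic hydroxylation (ene reaction followed by a [2,3]-sigmatropic shift) can only functionalise C3, the sole allylic CH2 of the exocyclic alkene since C5 is quaternary, and oxygen should be delivered to the α face because the β face of C3 is 1,3-diaxial to the axial C14 methyl, giving the equatorial 3α-alcohol while the electron-poor enone stays untouched.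

Step 5
Reactants: 8 (4aS,6R)-6-hydroxy-4a-methyl-5-methylidene-4,4a,5,6,7,8-hexahydronaphthalen-2(3H)-one
Product: 9 (4aR,5R,6R)-6-hydroxy-4a,5-dimethyl-4,4a,5,6,7,8-hexahydronaphthalen-2(3H)-one (3α-hydroxy-4β,5β-dimethyl)
Conditions: [Ir(cod)(PCy3)(py)]PF6 (5 mol%), H2 (1 atm), CH2Cl2, rt
Reagents that add atoms: none
Why: In this hydroxyl-directed (Crabtree) hydrogenation the iridium centre bound to the 3α-OH should deliver hydrogen to the α face of the exocyclic alkene, which is also the face opposite the axial C14 methyl, so that H-4 is α and C15 is β (trans to the hydroxyl, cis to C14), while the conjugated trisubstituted C9=C10 bond remains.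

Step 6
Reactants: 9 (4aR,5R,6R)-6-hydroxy-4a,5-dimethyl-4,4a,5,6,7,8-hexahydronaphthalen-2(3H)-one
Product: 10 (4aR,5R,6R)-6-(tert-butyldimethylsilyloxy)-4a,5-dimethyl-4,4a,5,6,7,8-hexahydronaphthalen-2(3H)-one
Conditions: TBSCl, imidazole, DMF, rt
Reagents that add atoms: tert-butyldimethylsilyl chloride CC(C)(C)[Si](C)(C)Cl
Why: Standard silylation of the secondary alcohol protects O-3 against the strong base and the peracid used later and affects no stereocentre.

Step 7
Reactants: 10 (4aR,5R,6R)-6-(tert-butyldimethylsilyloxy)-4a,5-dimethyl-4,4a,5,6,7,8-hexahydronaphthalen-2(3H)-one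
Product: 11 cis-fused (10β-H) 8-silyloxy Δ8 enol ether carrying 3α-OTBS and the 4β- and 5β-methyl groups
Conditions: [(Ph3P)CuH]6 (0.3 equiv), TBSCl (2 equiv), benzene, rt
Reagents that add atoms: tert-butyldimethylsilyl chloride CC(C)(C)[Si](C)(C)Cl
Why: Stryker conjugate reduction delivers hydride to C10 and in situ O-silylation fixes the enolate as the regiodefined Δ8 silyl enol ether; as in copper-mediated conjugate additions to other 4a-methyl octalones, hydride should add through a chair-like transition state on the β face to give the cis ring junction (10β-H).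

Step 8
Reactants: 11 cis-fused 8-silyloxy Δ8 enol ether
Product: 13 cis-fused 3α,9β-bis(tert-butyldimethylsilyloxy)-4β,5β-dimethyl-10β-H decalin-8-one, via silyloxy epoxide 12 (not isolated)
Conditions: m-CPBA, NaHCO3, CH2Cl2, −20 → 0 °C
Reagents that add atoms: m-chloroperbenzoic acid OOC(=O)c1cccc(Cl)c1
Why: Rubottom oxidation: the peracid should epoxidise the enol ether on the convex β face of the cis-decalin (the α face of C9 is shielded by the axial C4–C5 bond of ring A), and silyloxy epoxide 12 opens with 1,4-silyl migration to the equatorial 9β-silyloxy ketone.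

Step 9
Reactants: 13 cis-fused 3α,9β-bis(tert-butyldimethylsilyloxy) decalin-8-one; 14 2-bromopropene
Product: 17 3α,9β-bis(tert-butyldimethylsilyloxy)-10βH-eremophil-11-en-8-one, via lithium enolate 15 (not isolated), via chlorozinc enolate 16 (not isolated)
Conditions: LiN(iPr)2, THF, −78 °C; ZnCl2, −78 → 0 °C; then 14, Pd2(dba)3 (2.5 mol%), P(t-Bu)3 (5 mol%), rt
Reagents that add atoms: none
Why: Palladium-catalysed α-alkenylation of a ketone zinc enolate (Negishi-type enolate coupling): kinetic deprotonation should take the C7 methylene rather than the silyloxy-substituted C9 methine, palladium should bind C7 on the convex β face so that reductive elimination places isopropenyl equatorial (7β, also the thermodynamic epimer), and the weakly basic zinc enolate should not enolise the product toward the conjugated isopropylidene ketone.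

Step 10
Reactants: 17 3α,9β-bis(tert-butyldimethylsilyloxy)-10βH-eremophil-11-en-8-one
Product: 18 3α,9β-dihydroxy-10βH-eremophil-11-en-8-one
Conditions: HF·pyridine, THF, 0 °C → rt
Reagents that add atoms: none
Why: Fluoride-mediated desilylation under non-basic conditions should free both hydroxyls without epimerising C7 or C9, without α-ketol shift and without moving the alkene into conjugation.

Step 11
Reactants: 18 3α,9β-dihydroxy-10βH-eremophil-11-en-8-one; 19 3-methylbut-2-enoyl chloride (senecioyl chloride)
Product: 21 (3R,4R,5R,7R,9R,10S)-8-oxo-10βH-eremophil-11-ene-3α,9β-diyl bis(3-methylbut-2-enoate), via 3-mono-senecioate 20 (not isolated)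
Conditions: 19 (3 equiv in all), pyridine, DMAP (cat.), CH2Cl2, 0 °C → rt
Reagents that add atoms: 3-methylbut-2-enoyl chloride (second equivalent of 19) CC(C)=CC(Cl)=O
Why: DMAP-catalysed esterification through the acylpyridinium ion acylates each equatorial secondary hydroxyl with one equivalent of the acid chloride: the more nucleophilic C3 carbinol should react first to mono-ester 20 and the C9 ketol hydroxyl then takes up the second equivalent, pyridine being preferred to trialkylamines to suppress deconjugation of the acyl group through a vinylketene, and no stereocentre is touched.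

**Compound list**

1 | 2-methylcyclohexane-1,3-dione | CC1C(=O)CCCC1=O | starting material
2 | methyl vinyl ketone (but-3-en-2-one) | CC(=O)C=C | starting material
3 | 2-methyl-2-(3-oxobutyl)cyclohexane-1,3-dione | CC(=O)CCC1(C)C(=O)CCCC1=O | intermediate
4 | proline enamine of the side-chain ketone of 3 (not isolated) | C=C(CCC1(C)C(=O)CCCC1=O)N1CCC[C@H]1C(=O)O | intermediate
5 | cis-fused bicyclic ketol, 10-hydroxy cis to the C5 methyl (not isolated) | C1C[C@@]2(C)[C@](O)(CCCC2=O)CC1=O | intermediate
6 | (S)-Wieland–Miescher ketone, (S)-8a-methyl-3,4,8,8a-tetrahydronaphthalene-1,6(2H,7H)-dione | C1C[C@@]2(C)C(CCCC2=O)=CC1=O | intermediate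
7 | (R)-4a-methyl-5-methylidene-4,4a,5,6,7,8-hexahydronaphthalen-2(3H)-one | C1C[C@@]2(C)C(CCCC2=C)=CC1=O | intermediate
8 | (4aS,6R)-6-hydroxy-4a-methyl-5-methylidene-4,4a,5,6,7,8-hexahydronaphthalen-2(3H)-one (3α-OH) | C1C[C@@]2(C)C(CC[C@@H](O)C2=C)=CC1=O | intermediate
9 | (4aR,5R,6R)-6-hydroxy-4a,5-dimethyl-4,4a,5,6,7,8-hexahydronaphthalen-2(3H)-one (3α-OH, 4β-Me, 5β-Me) | C1C[C@@]2(C)C(CC[C@@H](O)[C@@H]2C)=CC1=O | intermediate
10 | TBS ether of 9 | C1C[C@@]2(C)C(CC[C@@H](O[Si](C)(C)C(C)(C)C)[C@@H]2C)=CC1=O | intermediate
11 | cis-fused (10β-H) 8-(TBS-oxy) Δ8 enol ether with 3α-OTBS, 4β-Me, 5β-Me | C1C[C@@]2(C)[C@H](CC[C@@H](O[Si](C)(C)C(C)(C)C)[C@@H]2C)C=C1O[Si](C)(C)C(C)(C)C | intermediate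
12 | 8-(TBS-oxy)-8,9β-epoxide of 11 (not isolated) | C1C[C@@]2(C)[C@H](CC[C@@H](O[Si](C)(C)C(C)(C)C)[C@@H]2C)[C@@H](O3)[C@]13O[Si](C)(C)C(C)(C)C | intermediate
13 | cis-fused 3α,9β-bis(TBS-oxy)-4β,5β-dimethyl-10β-H decalin-8-one | C1C[C@@]2(C)[C@H](CC[C@@H](O[Si](C)(C)C(C)(C)C)[C@@H]2C)[C@@H](O[Si](C)(C)C(C)(C)C)C1=O | intermediate
14 | 2-bromopropene | CC(Br)=C | starting material
15 | lithium enolate of 13 toward C7 (not isolated) | [Li+].[O-]C1=CC[C@@]2(C)[C@H](CC[C@@H](O[Si](C)(C)C(C)(C)C)[C@@H]2C)[C@H]1O[Si](C)(C)C(C)(C)C | intermediate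
16 | chlorozinc enolate of 13 toward C7 (not isolated) | Cl[Zn]OC1=CC[C@@]2(C)[C@H](CC[C@@H](O[Si](C)(C)C(C)(C)C)[C@@H]2C)[C@H]1O[Si](C)(C)C(C)(C)C | intermediate
17 | 3α,9β-bis(TBS-oxy)-10βH-eremophil-11-en-8-one (7β-isopropenyl) | C=C(C)[C@H]1C[C@@]2(C)[C@H](CC[C@@H](O[Si](C)(C)C(C)(C)C)[C@@H]2C)[C@@H](O[Si](C)(C)C(C)(C)C)C1=O | intermediate
18 | 3α,9β-dihydroxy-10βH-eremophil-11-en-8-one | C=C(C)[C@H]1C[C@@]2(C)[C@H](CC[C@@H](O)[C@@H]2C)[C@@H](O)C1=O | intermediate
19 | 3-methylbut-2-enoyl chloride (senecioyl chloride) | CC(C)=CC(Cl)=O | starting material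
20 | 9β-hydroxy-3α-(3-methylbut-2-enoyloxy)-10βH-eremophil-11-en-8-one (3-mono-senecioate, not isolated) | C=C(C)[C@H]1C[C@@]2(C)[C@H](CC[C@@H](OC(=O)C=C(C)C)[C@@H]2C)[C@@H](O)C1=O | intermediate
21 | (3R,4R,5R,7R,9R,10S)-8-oxo-10βH-eremophil-11-ene-3α,9β-diyl bis(3-methylbut-2-enoate) | C=C(C)[C@H]1C[C@@]2(C)[C@H](CC[C@@H](OC(=O)C=C(C)C)[C@@H]2C)[C@@H](OC(=O)C=C(C)C)C1=O | target

**Step count.** 11 steps in total; the longest linear sequence is 11 steps (from 1).

**Steps most likely to fail**

Step 4. Oxygen transfer to C3 may lose facial control (3β-alcohol), or the allylic alcohol may be over-oxidised to the enone. The fallback sets out from 6 and comes back at 10; it hydroxylates an enolate before methylenation instead of oxidising an allylic C–H after it. The conjugated carbonyl of 6 is masked selectively with ethane-1,2-dithiol (TsOH, AcOH) as the enone dithiolane F1. The remaining C4 ketone is enolised toward C3 and oxidised anti to the axial C14 methyl (KN(SiMe3)2, then 2-(phenylsulfonyl)-3-phenyloxaziridine, −78 °C) to the 3α-hydroxy ketone F2. Silylation (TBSOTf, 2,6-lutidine) gives the silyl ether F3, and Petasis methylenation (Cp2TiMe2, toluene, 70 °C) gives the 4-methylidene dithiolane F4. Unmasking (MeI, CaCO3, aqueous MeCN) gives the 3α-silyloxy-4-methylidene enone F5. Hydrogenation of the exocyclic alkene from the α face (RhCl(PPh3)3, H2) then gives 10.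

Step 7. Hydride may be delivered to the α face of C10 (trans ring fusion), or the carbonyl may be reduced 1,2. The fallback sets out from 10 and comes back at 11. Heterogeneous hydrogenation (H2, Pd/C, EtOAc) should give the cis-fused saturated ketone F6. Enol silylation under equilibrating conditions (TBSOTf, Et3N, CH2Cl2) should then give the Δ8 enol ether 11, the more stable enol ether of a cis-fused ketone of this type.

Step 9. Transmetalation or reductive elimination may be sluggish at the hindered α-silyloxy ketone, or the product may enolise and the alkene migrate into conjugation.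

**Further compounds**

F1 | step 4 | enone dithiolane of 6 (C8 spiro-1,3-dithiolane, C4 ketone free) | C1C[C@@]2(C)C(CCCC2=O)=CC13SCCS3
F2 | step 4 | 3α-hydroxy C4 ketone dithiolane | C1C[C@@]2(C)C(CC[C@@H](O)C2=O)=CC13SCCS3
F3 | step 4 | 3α-(TBS-oxy) C4 ketone dithiolane | C1C[C@@]2(C)C(CC[C@@H](O[Si](C)(C)C(C)(C)C)C2=O)=CC13SCCS3
F4 | step 4 | 3α-(TBS-oxy)-4-methylidene dithiolane | C1C[C@@]2(C)C(CC[C@@H](O[Si](C)(C)C(C)(C)C)C2=C)=CC13SCCS3
F5 | step 4 | 3α-(TBS-oxy)-4-methylidene Δ9(10)-en-8-one | C1C[C@@]2(C)C(CC[C@@H](O[Si](C)(C)C(C)(C)C)C2=C)=CC1=O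
F6 | step 7 | cis-fused 3α-(TBS-oxy)-4β,5β-dimethyl-10β-H decalin-8-one | C1C[C@@]2(C)[C@H](CC[C@@H](O[Si](C)(C)C(C)(C)C)[C@@H]2C)CC1=O
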